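The green run, with second reagent at half the dusk charge, is my starting point: I want the curve of the target's share against time, solved at both ends and then joined.

| flask | substrate | partner | second reagent | third reagent | temperature | remark | time |
|---|---|---|---|---|---|---|---|
| green | 0.44 M | 0.396 M | 0.33 M | 0.528 M | 55 °C | run made earlier |  |
| dusk | 0.44 M | 0.396 M | 0.660 M | 0.528 M | 55 °C |  | 12 h |
| winter | 0.44 M | 0.396 M | 0.660 M | 0.528 M | −5 °C |  | 12 h |
| summer | 0.44 M | 0.396 M | 0.660 M | 0.528 M | 25 °C |  | 12 h |

- green (time / h: target / %, side product / %, substrate / %): 0.667: 0.4, 0.4, 36.1; 1.33: 1.7, 1.2, 23.2; 2.00: 2.2, 2.7, 17.8; 2.50: 3.6, 4.5, 14.4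

(standard deviation of a reading: 0.3 percentage points)

- in percentages every species weighs as the substrate in it: one side product counts as two
- what may be going on: substrate + partner -> intermediate A; second reagent + intermediate A -> intermediate B; third reagent + intermediate B -> target; substrate + target -> side product
- the earlier runs do not show what temperature does; that part of a forecast is a guess

1. the best flask by share of target in all that became target or side product; "all alike" if 1.5 percentage points covers them all (dusk / winter / summer / all alike)
2. share of target in all that became target or side product, dusk
3. share of target in all that became target or side product, winter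
4. share of target in all that became target or side product, summer

Early on, target must come through a chain of two intermediates, so it grows about as the cube of time, and substrate attacks each target molecule in a pseudo-first-order way. Integrating this, with side product counted as two and c(substrate) held steady, gives side product over target = k·c(substrate)·t/2. The share therefore starts high and falls. From the last two green readings I take the attack constant 8.76 M⁻¹ h⁻¹, at 55 °C. The green readings show more target than side product at 1.33 h, 1.7% against 1.2%, but less at 2.00 h, 2.2% against 2.7%, so as read the crossing lies between these two readings, and the last green reading shows a share of 44.4%.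

At the far end I estimate, for partner used up, that the surplus substrate makes side product of 20.0% and that the share climbs towards 80.0%. So the curve falls, passes a trough and rises. I place dusk on the rising branch, between 44.4% and 80.0%, and guess that cold holds winter on the early branch, making it the best flask.

The forecast says winter, with 62% for dusk, 80% for winter and 55% for summer: “Winter resembles a very early time, when target has barely begun reacting”.

The flasks give 59.5% for dusk, 85.7% for winter and 49.1% for summer, so winter is best.

    substrate + partner → intermediate A (k = 0.0116 M⁻¹ min⁻¹, Ea = 65.0 kJ mol⁻¹)
    second reagent + intermediate A → intermediate B (k = 2.01 × 10⁻⁴ M⁻¹ min⁻¹, Ea = 73.0 kJ mol⁻¹)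
    third reagent + intermediate B → target (k = 0.00440 M⁻¹ min⁻¹, Ea = 56.0 kJ mol⁻¹)
    substrate + target → side product (k = 0.0151 M⁻¹ min⁻¹, Ea = 57.0 kJ mol⁻¹)
    (constants at 25 °C)

In winter, intermediate A's half-life by the second step is 98 d, far longer than substrate's 57 h by the first step. In winter at 12.0 h, intermediate A holds 14.8% and target rounds to 0%. Dividing 8.76 M⁻¹ h⁻¹ by the factor 110 for the cold, with 85.2% of the substrate left, gives a ratio of 0.184 and a winter share of 84.5%. In the neighbour of winter charged with 1.6 M of partner, 51.8% of the substrate is left, so the same reckoning, on the substrate left at the end, gives a ratio of 0.112 and a share of 89.9%; the computed flask gives 89.7%.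

The earlier runs and the new flask stem from a simulated flask on assumed constants, noise included.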